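**Plan**

- Retrosynthetic cuts: chromene O1–C2 and C4–C4a (prenal annulation); prenyl CH2–CH= with re-closure of C(=O)–CH2 to a cyclobutanol; aryl–C(carbinol); C3–CH3; last the two cyclobutane bonds C1–C(acetal) and C2–CH2.
- Enabling feature: on the cyclohexene (C1 aroyl, C2 prenyl, C3(Me)=C4, C5, C6 Ph) the ketone carbon on C1 and the prenyl CH2 on C2 are cis and vicinal. They are C7 and C8 of a cyclobutanone fused across C1–C2, and C3 is the carbonyl of the enone that undergoes the [2+2].
- Forward order: the six-membered ring comes from 4-phenylcyclohexanone; the cyclobutane is closed photochemically; C3=O becomes C3(Me)=C4; the aryl adds to the cyclobutanone; Pd opens the four-membered ring while attaching the isobutenyl unit; the chromene ring closes last.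
- Stereochemistry: C6 (R) from enantioselective deprotonation of the prochiral ketone; C1 (R) from bonding anti to the phenyl in the photocycloaddition; C2 (S) from the cis ring fusion; none is disturbed afterwards.

Key step: step 3

Assumption: the chiral amide is taken to differentiate the enantiotopic α-protons of 4-phenylcyclohexanone in the sense known for 4-tert-butylcyclohexanone, so the (S,S)-amide should give the (R)-enol silane; if the sense is opposite, the (R,R)-amide is used. Optical purity short of complete should be raised by recrystallising a crystalline intermediate such as 7.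

**Route**

Step 1
Reactants: 1 4-phenylcyclohexan-1-one
Product: 3 (R)-trimethyl[(4-phenylcyclohex-1-en-1-yl)oxy]silane, via lithium enolate 2 (not isolated)
Conditions: (S,S)-[PhCH(Me)]2NLi (from the amine + n-BuLi), TMSCl (in situ quench), THF, −100 → −78 °C
Reagents that add atoms: trimethylsilyl chloride, C[Si](C)(C)Cl
Why: Enantioselective deprotonation (desymmetrisation) of the prochiral 4-substituted cyclohexanone by a C2-symmetric chiral lithium amide removes one of the two enantiotopic axial α-protons and the enolate is silylated as it forms, which sets the remote C4 stereocentre as R.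

Step 2
Reactants: 3 (R)-trimethyl[(4-phenylcyclohex-1-en-1-yl)oxy]silane
Product: 4 (R)-4-phenylcyclohex-2-en-1-one
Conditions: Pd(OAc)2 (10 mol %), O2 (1 atm), DMSO, rt
Reagents that add atoms: none
Why: Saegusa–Ito oxidation (palladation of the silyl enol ether at C2, then β-hydride elimination) places the double bond where the enol ether was, and the stereocentre, now γ to the carbonyl, is carried through under neutral conditions.

Step 3
Reactants: 4 (R)-4-phenylcyclohex-2-en-1-one; 5 1,1-dimethoxyethene
Product: 7 (1S,5R,6S)-7,7-dimethoxy-5-phenylbicyclo[4.2.0]octan-2-one (cis-fused; phenyl trans to C7), via trans-fused C1 epimer 6 (not isolated)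
Conditions: 5 (15 equiv), hν (350 nm, Pyrex), CH2Cl2, −40 °C; then basic Al2O3, Et2O, rt
Reagents that add atoms: 1,1-dimethoxyethene (5), C=C(OC)OC
Why: n→π* excitation and intersystem crossing give the triplet enone, which bonds to the electron-rich ketene acetal to form a triplet 1,4-diradical that collapses after spin inversion, the acetal carbon ending on the enone β-carbon (C6) and the CH2 on the α-carbon (C1); this is the classical head-to-tail enone–ketene acetal [2+2] photocycloaddition. The cyclobutane, the only ring formed, is closed by recombination of that 1,4-diradical across the former C=C bond, i.e. a stepwise [2+2] annulation onto C1–C6. C6 is set by bond formation at the β-carbon on the face opposite the neighbouring C5 phenyl group (1,2-induction from the single stereocentre of 4). C1 is α to the ketone and is set thermodynamically, the alumina treatment converting any trans-fused adduct 6 into the cis-fused bicycle. The step needs head-to-tail regiochemistry, supplied by the polarised triplet enone and the donor alkene, and anti facial selectivity, supplied by the bulk of the phenyl group next to the reacting carbon. A large excess of 5 and low temperature should let bimolecular capture of the triplet outrun unimolecular aryl-migration rearrangement of the 4-aryl enone.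

Step 4
Reactants: 7 (1S,5R,6S)-7,7-dimethoxy-5-phenylbicyclo[4.2.0]octan-2-one
Product: 9 (1S,5R,6S)-7,7-dimethoxy-5-phenylbicyclo[4.2.0]oct-2-en-2-yl trifluoromethanesulfonate, via lithium enolate 8 (not isolated)
Conditions: LDA, THF, −78 °C; PhNTf2, −78 → 0 °C
Reagents that add atoms: N-phenylbis(trifluoromethanesulfonimide), O=S(=O)(N(c1ccccc1)S(=O)(=O)C(F)(F)F)C(F)(F)F
Why: Kinetic enolate formation removes a proton from the accessible C3 methylene and not from the ring-fusion methine C1, and O-triflation then fixes the Δ2 position of the future trisubstituted alkene without touching the three stereocentres.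

Step 5
Reactants: 9 (1S,5R,6S)-7,7-dimethoxy-5-phenylbicyclo[4.2.0]oct-2-en-2-yl trifluoromethanesulfonate
Product: 10 (1S,5R,6R)-7,7-dimethoxy-2-methyl-5-phenylbicyclo[4.2.0]oct-2-ene
Conditions: MeZnCl, Pd(PPh3)4 (5 mol %), THF, rt → 50 °C
Reagents that add atoms: methylzinc chloride, C[Zn]Cl
Why: Negishi cross-coupling of the alkenyl triflate replaces OTf by CH3 with retention of the double-bond position, and the ketal is inert to the organozinc reagent.

Step 6
Reactants: 10 (1S,5R,6R)-7,7-dimethoxy-2-methyl-5-phenylbicyclo[4.2.0]oct-2-ene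
Product: 11 (1S,5R,6R)-2-methyl-5-phenylbicyclo[4.2.0]oct-2-en-7-one
Conditions: 1 M aq. HCl, THF, 0 °C → rt
Reagents that add atoms: water, O
Why: Acid-catalysed ketal hydrolysis is fast for the cyclobutanone dimethyl ketal under dilute acid that spares the trisubstituted alkene, and the α ring-fusion centre stays cis because the cis-fused bicyclo[4.2.0] skeleton is strongly preferred.

Step 7
Reactants: 12 5-methoxybenzene-1,3-diol
Product: 13 1-methoxy-3,5-bis(methoxymethoxy)benzene
Conditions: MOMCl, i-Pr2NEt, CH2Cl2, 0 °C → rt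
Reagents that add atoms: chloromethyl methyl ether, COCCl
Why: Williamson-type O-alkylation of both phenols gives the bis-MOM ether, whose two acetal groups will jointly direct lithiation to the carbon between them.

Step 8
Reactants: 11 (1S,5R,6R)-2-methyl-5-phenylbicyclo[4.2.0]oct-2-en-7-one; 13 1-methoxy-3,5-bis(methoxymethoxy)benzene
Product: 15 (1S,5R,6R,7R)-7-[4-methoxy-2,6-bis(methoxymethoxy)phenyl]-2-methyl-5-phenylbicyclo[4.2.0]oct-2-en-7-ol (aryl on the convex face; the C7 epimer would serve equally), via aryllithium 14 (not isolated)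
Conditions: 13, n-BuLi, THF, 0 °C; then 11, −78 → −40 °C; aq. NH4Cl
Reagents that add atoms: 1-methoxy-3,5-bis(methoxymethoxy)benzene (13), COCOc1cc(OC)cc(OCOC)c1
Why: Directed ortho-metalation between the two MOM ethers gives the 2-lithio arene, which should undergo 1,2-addition to the strained, highly electrophilic cyclobutanone from its convex face faster than it enolises it; the configuration of the carbinol carbon is of no consequence because it becomes the ketone carbon.

Step 9
Reactants: 15 (1S,5R,6R,7R)-7-[4-methoxy-2,6-bis(methoxymethoxy)phenyl]-2-methyl-5-phenylbicyclo[4.2.0]oct-2-en-7-ol; 16 1-bromo-2-methylprop-1-ene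
Product: 17 [4-methoxy-2,6-bis(methoxymethoxy)phenyl][(1R,2S,6R)-3-methyl-2-(3-methylbut-2-en-1-yl)-6-phenylcyclohex-3-en-1-yl]methanone
Conditions: 16 (2 equiv), Pd(OAc)2 (5 mol %), rac-BINAP (10 mol %), Cs2CO3, toluene, 70 °C
Reagents that add atoms: 1-bromo-2-methylprop-1-ene (16), CC(C)=CBr
Why: Palladium-catalysed ring-opening cross-coupling of a tertiary cyclobutanol with a vinyl halide: oxidative addition of 16, palladium alkoxide formation, strain-releasing β-carbon elimination toward the unhindered C8 methylene (not the crowded ring-fusion carbon C6) and C(sp3)–C(sp2) reductive elimination, favoured over β-hydride elimination by the chelating bisphosphine, should give the aryl ketone and the prenyl chain with the cis C1/C2 relationship inherited from the cyclobutane.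

Step 10
Reactants: 17 [4-methoxy-2,6-bis(methoxymethoxy)phenyl][(1R,2S,6R)-3-methyl-2-(3-methylbut-2-en-1-yl)-6-phenylcyclohex-3-en-1-yl]methanone
Product: 18 (2,6-dihydroxy-4-methoxyphenyl)[(1R,2S,6R)-3-methyl-2-(3-methylbut-2-en-1-yl)-6-phenylcyclohex-3-en-1-yl]methanone
Conditions: 3 M aq. HCl, MeOH, 40 °C
Reagents that add atoms: none
Why: Acid-catalysed acetal exchange in methanol cleaves both aryl MOM ethers, which are activated by the ortho carbonyl, under conditions mild enough for the prenyl and ring alkenes and the ketone α-centre.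

Step 11
Reactants: 18 (2,6-dihydroxy-4-methoxyphenyl)[(1R,2S,6R)-3-methyl-2-(3-methylbut-2-en-1-yl)-6-phenylcyclohex-3-en-1-yl]methanone; 19 3-methylbut-2-enal
Product: 21 (7-hydroxy-5-methoxy-2,2-dimethyl-2H-chromen-8-yl)[(1R,2S,6R)-3-methyl-2-(3-methylbut-2-en-1-yl)-6-phenylcyclohex-3-en-1-yl]methanone, via ortho-quinone methide 20 (not isolated)
Conditions: 19 (1.2 equiv), ethylenediammonium diacetate (20 mol %), toluene, 110 °C
Reagents that add atoms: 3-methylbut-2-enal (19), CC(C)=CC=O
Why: Amine-salt-catalysed Knoevenagel-type condensation at either of the two equivalent free ring carbons ortho to a phenol gives an ortho-quinone methide that closes by oxa-6π electrocyclisation to the 2,2-dimethyl-2H-chromene, the second phenol being held back by its hydrogen bond to the ketone and by the limited amount of aldehyde.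

**Compound list**

1 | 4-phenylcyclohexan-1-one | O=C1CCC(CC1)c1ccccc1 | starting material
2 | lithium (R)-4-phenylcyclohex-1-en-1-olate (not isolated) | [Li]OC1=CC[C@H](c2ccccc2)CC1 | intermediate
3 | (R)-trimethyl[(4-phenylcyclohex-1-en-1-yl)oxy]silane | C[Si](C)(C)OC1=CC[C@H](c2ccccc2)CC1 | intermediate
4 | (R)-4-phenylcyclohex-2-en-1-one | O=C1CC[C@@H](c2ccccc2)C=C1 | intermediate
5 | 1,1-dimethoxyethene | C=C(OC)OC | starting material
6 | (1R,5R,6S)-7,7-dimethoxy-5-phenylbicyclo[4.2.0]octan-2-one, trans-fused (not isolated) | O=C1CC[C@@H](c2ccccc2)[C@H]2[C@H]1CC2(OC)OC | intermediate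
7 | (1S,5R,6S)-7,7-dimethoxy-5-phenylbicyclo[4.2.0]octan-2-one, cis-fused, phenyl trans to C7 | O=C1CC[C@@H](c2ccccc2)[C@H]2[C@@H]1CC2(OC)OC | intermediate
8 | lithium (1S,5R,6S)-7,7-dimethoxy-5-phenylbicyclo[4.2.0]oct-2-en-2-olate (not isolated) | [Li]OC1=CC[C@@H](c2ccccc2)[C@H]2[C@@H]1CC2(OC)OC | intermediate
9 | (1S,5R,6S)-7,7-dimethoxy-5-phenylbicyclo[4.2.0]oct-2-en-2-yl trifluoromethanesulfonate | O=S(=O)(OC1=CC[C@@H](c2ccccc2)[C@H]2[C@@H]1CC2(OC)OC)C(F)(F)F | intermediate
10 | (1S,5R,6R)-7,7-dimethoxy-2-methyl-5-phenylbicyclo[4.2.0]oct-2-ene | CC1=CC[C@@H](c2ccccc2)[C@H]2[C@@H]1CC2(OC)OC | intermediate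
11 | (1S,5R,6R)-2-methyl-5-phenylbicyclo[4.2.0]oct-2-en-7-one | CC1=CC[C@@H](c2ccccc2)[C@H]2[C@@H]1CC2=O | intermediate
12 | 5-methoxybenzene-1,3-diol | COc1cc(O)cc(O)c1 | starting material
13 | 1-methoxy-3,5-bis(methoxymethoxy)benzene | COCOc1cc(OC)cc(OCOC)c1 | intermediate
14 | [4-methoxy-2,6-bis(methoxymethoxy)phenyl]lithium (not isolated) | [Li]c1c(OCOC)cc(OC)cc1OCOC | intermediate
15 | (1S,5R,6R,7R)-7-[4-methoxy-2,6-bis(methoxymethoxy)phenyl]-2-methyl-5-phenylbicyclo[4.2.0]oct-2-en-7-ol | CC1=CC[C@@H](c2ccccc2)[C@H]2[C@@H]1C[C@]2(O)c1c(OCOC)cc(OC)cc1OCOC | intermediate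
16 | 1-bromo-2-methylprop-1-ene | CC(C)=CBr | starting material
17 | [4-methoxy-2,6-bis(methoxymethoxy)phenyl][(1R,2S,6R)-3-methyl-2-(3-methylbut-2-en-1-yl)-6-phenylcyclohex-3-en-1-yl]methanone | COCOc1cc(OC)cc(OCOC)c1C(=O)[C@@H]1[C@H](CC=C(C)C)C(C)=CC[C@H]1c1ccccc1 | intermediate
18 | (2,6-dihydroxy-4-methoxyphenyl)[(1R,2S,6R)-3-methyl-2-(3-methylbut-2-en-1-yl)-6-phenylcyclohex-3-en-1-yl]methanone | COc1cc(O)c(C(=O)[C@@H]2[C@H](CC=C(C)C)C(C)=CC[C@H]2c2ccccc2)c(O)c1 | intermediate
19 | 3-methylbut-2-enal | CC(C)=CC=O | starting material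
20 | (6Z)-3-hydroxy-5-methoxy-6-(3-methylbut-2-en-1-ylidene)-2-{[(1R,2S,6R)-3-methyl-2-(3-methylbut-2-en-1-yl)-6-phenylcyclohex-3-en-1-yl]carbonyl}cyclohexa-2,4-dien-1-one (not isolated) | COC1=CC(O)=C(C(=O)[C@@H]2[C@H](CC=C(C)C)C(C)=CC[C@H]2c2ccccc2)C(=O)/C1=C\C=C(C)C | intermediate
21 | (7-hydroxy-5-methoxy-2,2-dimethyl-2H-chromen-8-yl)[(1R,2S,6R)-3-methyl-2-(3-methylbut-2-en-1-yl)-6-phenylcyclohex-3-en-1-yl]methanone | COc1cc(O)c(C(=O)[C@@H]2[C@H](CC=C(C)C)C(C)=CC[C@H]2c2ccccc2)c2c1C=CC(C)(C)O2 | target

**Summary**

Total step count: 11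
Longest linear sequence: 10 steps (steps 1–6 and 8–11; step 7 is the one-step side branch)

**Steps most likely to fail**

1. Step 9. The β-carbon elimination may cut the other cyclobutane bond (toward the ring-fusion carbon), or the primary alkylpalladium may undergo β-hydride elimination before reductive elimination. Fallback: the C7–C8 bond is cut by polar means, setting out from cyclobutanone 11 and coming back at ketone 17. Claisen formylation at the C8 methylene (HCO2Et, NaH, THF) should give (1S,5R,6S,8Z)-8-(hydroxymethylidene)-2-methyl-5-phenylbicyclo[4.2.0]oct-2-en-7-one F1. Sodium methoxide in methanol should add to the strained ring carbonyl and trigger retro-Claisen ring opening to methyl (1R,2S,6R)-3-methyl-2-(2-oxoethyl)-6-phenylcyclohex-3-ene-1-carboxylate F2. Wittig olefination of the aldehyde with isopropylidenetriphenylphosphorane should give methyl (1R,2S,6R)-3-methyl-2-(3-methylbut-2-en-1-yl)-6-phenylcyclohex-3-ene-1-carboxylate F3. Acylation of aryllithium 14 by F3 (THF, −78 → 0 °C) then gives 17, the hindered ketone resisting a second addition. This replaces steps 8 and 9.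

2. Step 3. Unimolecular aryl-migration photorearrangement of the excited 4-aryl enone may compete with capture by the alkene, or bonding at the β-carbon may occur on the phenyl face and erode facial selectivity. Fallback: the cis C1/C2 pair is set by a [4+2] cycloaddition, setting out from arene 13 and coming back at ketone 17. An endo-selective Diels–Alder reaction of (E)-cinnamaldehyde with (E)-β-ocimene under chiral imidazolidinone (iminium) catalysis should give (1R,2S,6R)-3-methyl-2-(3-methylbut-2-en-1-yl)-6-phenylcyclohex-3-ene-1-carbaldehyde F4, with the formyl group cis to the prenyl group by the endo rule and trans to phenyl from the E-enal. Addition of aryllithium 14 (from 13) should give [4-methoxy-2,6-bis(methoxymethoxy)phenyl][(1R,2S,6R)-3-methyl-2-(3-methylbut-2-en-1-yl)-6-phenylcyclohex-3-en-1-yl]methanol F5 (either carbinol epimer), and periodinane (DMP) oxidation gives 17. This replaces steps 1–6, 8 and 9; step 7 still supplies 13.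

3. Step 11. A second annulation at the remaining phenol, or enolisation at C1 under the hot amine-salt conditions with loss of configuration, may occur. Fallback: the chromene is built by a sigmatropic route under neutral conditions, setting out from diol 18 and coming back at target 21. Mono-O-alkylation with 3-chloro-3-methylbut-1-yne (DBU, CuCl2 cat., MeCN, 0 °C) should give {2-hydroxy-4-methoxy-6-[(2-methylbut-3-yn-2-yl)oxy]phenyl}[(1R,2S,6R)-3-methyl-2-(3-methylbut-2-en-1-yl)-6-phenylcyclohex-3-en-1-yl]methanone F6. Heating in xylene (about 140 °C) should bring about aromatic propargyl Claisen rearrangement, 1,5-hydrogen shift and oxa-6π closure to 21.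

Further compounds
F1 | step 9 | (1S,5R,6S,8Z)-8-(hydroxymethylidene)-2-methyl-5-phenylbicyclo[4.2.0]oct-2-en-7-one | CC1=CC[C@@H](c2ccccc2)[C@H]2[C@@H]1/C(=C/O)C2=O
F2 | step 9 | methyl (1R,2S,6R)-3-methyl-2-(2-oxoethyl)-6-phenylcyclohex-3-ene-1-carboxylate | COC(=O)[C@@H]1[C@H](CC=O)C(C)=CC[C@H]1c1ccccc1
F3 | step 9 | methyl (1R,2S,6R)-3-methyl-2-(3-methylbut-2-en-1-yl)-6-phenylcyclohex-3-ene-1-carboxylate | COC(=O)[C@@H]1[C@H](CC=C(C)C)C(C)=CC[C@H]1c1ccccc1
F4 | step 3 | (1R,2S,6R)-3-methyl-2-(3-methylbut-2-en-1-yl)-6-phenylcyclohex-3-ene-1-carbaldehyde | O=C[C@@H]1[C@H](CC=C(C)C)C(C)=CC[C@H]1c1ccccc1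
F5 | step 3 | [4-methoxy-2,6-bis(methoxymethoxy)phenyl][(1R,2S,6R)-3-methyl-2-(3-methylbut-2-en-1-yl)-6-phenylcyclohex-3-en-1-yl]methanol | COCOc1cc(OC)cc(OCOC)c1C(O)[C@@H]1[C@H](CC=C(C)C)C(C)=CC[C@H]1c1ccccc1
F6 | step 11 | {2-hydroxy-4-methoxy-6-[(2-methylbut-3-yn-2-yl)oxy]phenyl}[(1R,2S,6R)-3-methyl-2-(3-methylbut-2-en-1-yl)-6-phenylcyclohex-3-en-1-yl]methanone | COc1cc(O)c(C(=O)[C@@H]2[C@H](CC=C(C)C)C(C)=CC[C@H]2c2ccccc2)c(OC(C)(C)C#C)c1
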